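# Proposed total synthesis of CNP0278889.1 by sulfone–epoxide macrocyclisation at C1–C2

Remark on the chemistry: the ring positions are labelled C1–C10 so that C4(CH3)–C5 is the epoxide, C6 carries the ester oxygen, C7 the isopropyl group, C8=C9 is the E alkene and C10 is the methyl carbinol. These labels are used for every intermediate, open-chain ones included; the names in the compound list follow systematic numbering.

## Analysis of the target

The target is a germacrane-type sesquiterpenoid ester: a ten-membered carbocycle fused to an oxirane (an 11-oxabicyclo[8.1.0]undec-4-ene) that carries a 4-hydroxybenzoate at C6. It has five stereocenters, 4S, 5R, 6R, 7S and 10R. C4–C7 are contiguous, whereas C10 is insulated from them by the alkene on one side and by three methylenes on the other, so it has to be set independently. Within the contiguous block the epoxide is the one derived from a Z alkene (ring bonds C3–C4 and C5–C6 cis on the oxirane), the epoxide oxygen and the C6 oxygen are erythro (same ring face), and the C6 oxygen and the C7 isopropyl group are syn along the chain C5–C6–C7–C8. The sensitive groups are the trisubstituted epoxide, which faces the C10 hydroxyl across the ring and would be opened transannularly by acid, the tertiary allylic alcohol, and the phenolic aryl ester, which does not tolerate strong base. The main difficulty is the medium ring: direct closure of a ten-membered carbocycle fights transannular strain, and the ring must hold one E alkene, one epoxidised Z alkene and a quaternary carbinol remote from the other stereocenters. The plan rests on the C10(CH3)(OH)–C1H2 unit next to the unfunctionalised C2 and C3 methylenes: a tertiary alcohol with an adjacent CH2 is what is left when a 2-methyl-2-alkenyloxirane is opened at its methylene carbon by a carbon nucleophile, and C2 can carry a sulfonyl group that makes it nucleophilic and is removed afterwards. The C4–C5 epoxide is held back as a Z alkene during that closure, which stiffens the chain and leaves a C6 allylic alcohol to direct the epoxidation at the end.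

## Retrosynthetic reasoning

**Ester and phenol (28 ⇒ 27 ⇒ 23 + 26).** The aryl ester C6–O bond is cut first, because the phenolic ester is the most base-labile group and because a free C6 hydroxyl is needed one step earlier. The phenol is masked as a silyl ether in 27 so that only the carboxyl group of 26 can acylate. Forward, the acylation must reach the secondary C6–OH of 23 and leave the tertiary C10–OH alone. Acid 26 comes from 24 in one operation.

**Epoxide (23 ⇒ 22).** The two C–O bonds of the oxirane are cut back to the Z alkene C4=C5 of diene diol 22. This is done late because the epoxide is acid-sensitive and would compete as an electrophile during the ring closure. Three stereochemical features (C4, C5 and their relation to C6) then follow from one existing stereocenter. The forward reaction has to oxidise only C4=C5 and deliver oxygen to the face that gives the erythro epoxy alcohol.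

**Protecting and activating groups (22 ⇒ 21 ⇒ 20).** The C6 silyl ether and a phenylsulfonyl group at C2 are added retrosynthetically. The sulfone turns the otherwise inert C2 methylene into a carbanion site and is removed reductively afterwards.

**Key disconnection (20 ⇒ 18, through 19).** The ring is opened at C1–C2. Cutting here places the nucleophile at the sulfone-bearing C2 and the electrophile at the methylene of a 2,2-disubstituted epoxide, whose opening gives the C10 tertiary alcohol directly. Other ring bonds would either create a stereocenter during closure or require an sp2 coupling in a strained ring. The gain is that the ring closure touches no stereocenter of the target. The forward reaction must attack C1 and not the allylic terminus C8.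

**C8=C9 alkene (18 ⇒ 14 + 16).** The E alkene is cut by an olefination disconnection, with a tetrazolyl sulfone at C8 and the aldehyde at C9. The aldehyde 16 carries the complete C10 stereocenter and comes from the chiral-pool epoxy alcohol 15 by oxidation, so C10 is bought and not made. The forward step has to be E-selective and must spare the epoxide.

**C8 functional group interchange (14 ⇒ 13 ⇒ 12 ⇒ 11 ⇒ 10).** The sulfone at C8 is traced back through the sulfide and the primary alcohol to the acyl group of an aldol adduct, with the C6 hydroxyl silylated on the way.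

**C6–C7 bond (10 ⇒ 8 + 5, through 9).** The C6–C7 bond is cut as a syn aldol between the isovaleryl imide 8 and the Z-enal 5. This sets C6 and C7 in one auxiliary-controlled step and brings in the isopropyl group with the enolate component. Imide 8 is made from 6 and 7.

**Z alkene (5 ⇒ 4 ⇒ 3 ⇒ 2 ⇒ 1).** The Z trisubstituted alkene C4=C5 with its C2–C3 chain is taken from the unsaturated lactone 1, in which the ring enforces the cis relation of C3 and C6. Ring opening to the amide 2, exchange of oxygen for the sulfonyl group at C2 (3, 4) and reduction give 5 without ever forming the alkene by an olefination.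

## Alternatives that were turned down

**Alternative 1:** The ring would be opened at C5–C6, between the alkene carbon and the carbinol carbon. Forward, the open-chain iodo aldehyde A2 would be treated with CrCl2 and a catalytic amount of NiCl2 under high dilution. Insertion into the C–I bond and addition to the aldehyde would give the macrocyclic dienol A1 with the C6 hydroxyl in place.
- For: carbonyl addition is among the most dependable ways to close a medium ring, the Z geometry of the iodoalkene is carried over unchanged, and no activating group has to be removed. A1 already has the free C6 hydroxyl that directs the epoxidation, and its C10 silyl ether could be cleaved in the final fluoride step, so after ring closure this alternative is up to two steps shorter than the chosen plan.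
- Against: the ring closure creates the C6 stereocenter, and the only control element is the adjacent C7 centre inside a flexible ten-membered transition state, so a mixture and an oxidation–reduction correction must be expected. A2 is an α-branched β,γ-unsaturated aldehyde whose C7–H is both α to the carbonyl and allylic, so loss of the C7 configuration or migration of C8=C9 into conjugation threatens before ring closure.
- Comparison: the chosen plan sets C6 and C7 together in an auxiliary-controlled aldol before the ring exists and closes the ring with a step that creates no stereocenter of the target. The price is the installation and removal of the sulfone.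

**Alternative 2:** Here the ten-membered ring is grown from a six-membered one: retrosynthetically C6–C7 is cut and C4–C9 is formed, which leads to the cis-1,2-dialkenylcyclohexane-1,3-diol A4. Forward, KH and 18-crown-6 would form the alkoxide of A4, the anionic oxy-Cope rearrangement would expand the ring, and PhNTf2 would trap the C4 enolate as the enol triflate A3.
- For: ring expansion sidesteps the entropic and transannular penalties of any direct ten-membered closure, and on this point it is stronger than the chosen plan. One ordered transition state forms C6–C7 with both stereocenters and fixes both ring alkenes.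
- Against: the burden moves to A4, which needs three contiguous stereocenters on the cyclohexane (two of them tertiary carbinols) and two alkenyl groups of defined geometry, one an acid-labile enol ether. The cis arrangement required for the Z C4=C5 and E C8=C9 pair forces a chair with one axial ring bond, so boat pathways and wrong alkene or stereocenter combinations compete. The triflate of A3 must still be exchanged for the C4 methyl group and the PMB ether removed.
- Comparison: the chosen plan relies on acyclic stereocontrol of well-understood type (aldol, chiral-pool epoxide) and keeps every stereochemical decision out of the ring-forming step. It concedes that its ring closure is a true medium-ring cyclisation.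

**Alternative 3:** The ring is cut at C3–C4, between the allylic methylene and the methyl-bearing alkene carbon, giving the iodo triene A6. Forward, 9-BBN would hydroborate the terminal alkene of A6 so that boron sits on C3, and PdCl2(dppf) with Cs2CO3 would couple this alkylborane with the C4 iodoalkene to give the macrocyclic bis-silyl ether A5.
- For: no stereocenter is formed in the closure, the Z geometry is fixed by the iodoalkene, the conditions are mild, and there is no traceless group to remove. A5 is the C10 triethylsilyl ether of compound 21 of the chosen route and is reached without the sulfone steps, so this alternative is at least as economical.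
- Against: the reductive elimination that forms the ten-membered ring must compete with β-hydride elimination and with intermolecular coupling, and B-alkyl Suzuki macrocyclisations are dependable for large rings but poorly supported for strained medium carbocycles. A6 also needs the quaternary C10 carbinol with an allyl group, which is less directly available in enantiopure form than an epoxide.
- Comparison: the chosen plan joins two sp3 carbons with a strain-activated electrophile that also delivers the C10 stereocenter from the chiral pool, and it needs no transition metal.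

Key step: step 13

## Route

Remark on the chemistry: lactone 1, oxazolidinone 6 and epoxy alcohol 15 are assumed to be purchased as such.

Step 1
Reactants: 1 4-methyl-5,6-dihydro-2H-pyran-2-one
Product: 2 (Z)-5-hydroxy-N-methoxy-N,3-dimethylpent-2-enamide
Conditions: MeNH(OMe)·HCl, Me3Al, CH2Cl2, 0 °C → rt
Reagents that add atoms: N,O-dimethylhydroxylamine hydrochloride, CNOC.Cl
Why: Weinreb aminolysis of a lactone: the amide MeClAlN(OMe)Me formed in the flask attacks the ring carbonyl and opens the ring by acyl substitution. The C=C bond is not touched, so the Z geometry is inherited from the ring.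

Step 2
Reactants: 2 (Z)-5-hydroxy-N-methoxy-N,3-dimethylpent-2-enamide
Product: 3 (Z)-N-methoxy-N,3-dimethyl-5-(phenylsulfanyl)pent-2-enamide
Conditions: PhSSPh, nBu3P, THF, rt
Reagents that add atoms: diphenyl disulfide, c1ccc(cc1)SSc1ccccc1
Why: Hata-type thioetherification: the primary alcohol is activated as an alkoxyphosphonium ion and displaced at once by benzenethiolate in an SN2 reaction. No isolable leaving group is formed that the amide oxygen could displace to re-form the lactone, and the β,β-disubstituted enamide is a poor acceptor for phosphine or thiolate.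

Step 3
Reactants: 3 (Z)-N-methoxy-N,3-dimethyl-5-(phenylsulfanyl)pent-2-enamide
Product: 4 (Z)-N-methoxy-N,3-dimethyl-5-(phenylsulfonyl)pent-2-enamide
Conditions: mCPBA (2.2 equiv), CH2Cl2, 0 °C → rt
Reagents that add atoms: 3-chloroperoxybenzoic acid, OOC(=O)c1cccc(Cl)c1
Why: Peracid oxidation of the sulfide through the sulfoxide to the sulfone. The amide-conjugated alkene is electron-poor and should not be epoxidised under these conditions.

Step 4
Reactants: 4 (Z)-N-methoxy-N,3-dimethyl-5-(phenylsulfonyl)pent-2-enamide
Product: 5 (Z)-3-methyl-5-(phenylsulfonyl)pent-2-enal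
Conditions: iBu2AlH (1.3 equiv), THF, −78 °C; aq. KNaC4H4O6
Reagents that add atoms: none
Why: Weinreb amide reduction: the chelated tetrahedral aluminium adduct is stable at −78 °C and releases the aldehyde only on work-up, so over-reduction is avoided. The sulfone is inert and the Z alkene is not exposed to acid or base.

Step 5
Reactants: 6 (R)-4-benzyl-1,3-oxazolidin-2-one; 7 3-methylbutanoyl chloride
Product: 8 (R)-4-benzyl-3-(3-methylbutanoyl)-1,3-oxazolidin-2-one
Conditions: Et3N, DMAP (cat.), CH2Cl2, 0 °C → rt
Reagents that add atoms: none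
Why: DMAP-catalysed N-acylation of the oxazolidinone by the acid chloride; the stereocenter of the auxiliary is not involved.

Step 6
Reactants: 8 (R)-4-benzyl-3-(3-methylbutanoyl)-1,3-oxazolidin-2-one; 5 (Z)-3-methyl-5-(phenylsulfonyl)pent-2-enal
Product: 10 (R)-4-benzyl-3-[(2R,3S,4Z)-3-hydroxy-5-methyl-7-(phenylsulfonyl)-2-(propan-2-yl)hept-4-enoyl]-1,3-oxazolidin-2-one, via dibutylboron Z-enolate 9 (not isolated)
Conditions: nBu2BOTf, iPr2NEt, CH2Cl2, 0 °C; then 5, −78 → 0 °C; pH 7 buffer, MeOH, 30% H2O2, 0 °C
Reagents that add atoms: none
Why: Evans syn aldol: soft enolisation gives the Z-boron enolate 9, which adds to the aldehyde through a closed Zimmerman–Traxler chair on the enolate face away from the benzyl group. With the (R)-auxiliary this sets C7 and C6 as the syn pair with the absolute configuration of the target. The enal has no sp3 α-hydrogen and reacts at −78 °C, so its Z geometry should survive.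

Step 7
Reactants: 10 (R)-4-benzyl-3-[(2R,3S,4Z)-3-hydroxy-5-methyl-7-(phenylsulfonyl)-2-(propan-2-yl)hept-4-enoyl]-1,3-oxazolidin-2-one
Product: 11 (R)-4-benzyl-3-[(2R,3S,4Z)-3-[(tert-butyldimethylsilyl)oxy]-5-methyl-7-(phenylsulfonyl)-2-(propan-2-yl)hept-4-enoyl]-1,3-oxazolidin-2-one
Conditions: TBSOTf, 2,6-lutidine, CH2Cl2, −78 → 0 °C
Reagents that add atoms: tert-butyldimethylsilyl trifluoromethanesulfonate, CC(C)(C)[Si](C)(C)OS(=O)(=O)C(F)(F)F
Why: Silylation of a hindered secondary alcohol with a silyl triflate and a non-nucleophilic base. The silyl ether blocks retro-aldol cleavage and survives the basic steps that follow.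

Step 8
Reactants: 11 (R)-4-benzyl-3-[(2R,3S,4Z)-3-[(tert-butyldimethylsilyl)oxy]-5-methyl-7-(phenylsulfonyl)-2-(propan-2-yl)hept-4-enoyl]-1,3-oxazolidin-2-one
Product: 12 (2S,3S,4Z)-3-[(tert-butyldimethylsilyl)oxy]-5-methyl-7-(phenylsulfonyl)-2-(propan-2-yl)hept-4-en-1-ol
Conditions: LiBH4, MeOH (1 equiv), THF, 0 °C
Reagents that add atoms: none
Why: Reductive cleavage of the N-acyloxazolidinone: hydride attacks the exocyclic carbonyl and the acyl carbon becomes the C8 primary alcohol. C7 is not epimerised, and the sulfone, alkene and silyl ether are inert to LiBH4.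

Step 9
Reactants: 12 (2S,3S,4Z)-3-[(tert-butyldimethylsilyl)oxy]-5-methyl-7-(phenylsulfonyl)-2-(propan-2-yl)hept-4-en-1-ol
Product: 13 5-{[(2R,3S,4Z)-3-[(tert-butyldimethylsilyl)oxy]-5-methyl-7-(phenylsulfonyl)-2-(propan-2-yl)hept-4-en-1-yl]sulfanyl}-1-phenyl-1H-tetrazole
Conditions: 1-phenyl-1H-tetrazole-5-thiol, PPh3, DIAD, THF, 0 °C → rt
Reagents that add atoms: 1-phenyl-1H-tetrazole-5-thiol, Sc1nnnn1-c1ccccc1
Why: Mitsunobu thioetherification of a primary alcohol with an acidic heteroaryl thiol; the SN2 displacement occurs at CH2, so no stereocenter is affected.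

Step 10
Reactants: 13 5-{[(2R,3S,4Z)-3-[(tert-butyldimethylsilyl)oxy]-5-methyl-7-(phenylsulfonyl)-2-(propan-2-yl)hept-4-en-1-yl]sulfanyl}-1-phenyl-1H-tetrazole
Product: 14 5-{[(2R,3S,4Z)-3-[(tert-butyldimethylsilyl)oxy]-5-methyl-7-(phenylsulfonyl)-2-(propan-2-yl)hept-4-en-1-yl]sulfonyl}-1-phenyl-1H-tetrazole
Conditions: (NH4)6Mo7O24·4H2O (10 mol %), 30% H2O2, EtOH, 0 °C → rt
Reagents that add atoms: hydrogen peroxide, OO
Why: Oxidation of the sulfide to the sulfone by H2O2 with (NH4)6Mo7O24 as catalyst. The peroxo species formed from this salt oxidises sulfur much faster than an isolated trisubstituted alkene, so C4=C5 and the silyl ether should be kept.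

Step 11
Reactants: 15 (S)-(2-methyloxiran-2-yl)methanol
Product: 16 (R)-2-methyloxirane-2-carbaldehyde
Conditions: Pr4N[RuO4] (5 mol %), N-methylmorpholine N-oxide, 4 Å MS, CH2Cl2, rt; filtered through silica, solution used at once
Reagents that add atoms: none
Why: Ley–Griffith oxidation of a primary epoxy alcohol under neutral conditions. The α-carbon is quaternary, so the C10 stereocenter cannot epimerise; the volatile aldehyde is not isolated neat.

Step 12
Reactants: 14 5-{[(2R,3S,4Z)-3-[(tert-butyldimethylsilyl)oxy]-5-methyl-7-(phenylsulfonyl)-2-(propan-2-yl)hept-4-en-1-yl]sulfonyl}-1-phenyl-1H-tetrazole; 16 (R)-2-methyloxirane-2-carbaldehyde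
Product: 18 tert-butyl(dimethyl){[(1E,3S,4R,5Z)-6-methyl-1-[(2S)-2-methyloxiran-2-yl]-8-(phenylsulfonyl)-3-(propan-2-yl)octa-1,5-dien-4-yl]oxy}silane, via potassium sulfonyl carbanion 17 (not isolated)
Conditions: KN(SiMe3)2 (1.05 equiv), DME, −60 °C; then 16 (2 equiv), −60 °C → rt
Reagents that add atoms: none
Why: Julia–Kocienski olefination: the base deprotonates only the tetrazolyl sulfone CH2, which is several pKa units more acidic than the CH2 next to the phenyl sulfone, to give 17. Addition to 16, Smiles rearrangement and loss of SO2 and the tetrazololate give the alkene; the potassium counter-ion, DME and the quaternary α-carbon of 16 favour the anti adduct and hence the E alkene. Aldehyde 16 cannot enolise, so the epoxide stereocenter is carried over intact.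

Step 13
Reactants: 18 tert-butyl(dimethyl){[(1E,3S,4R,5Z)-6-methyl-1-[(2S)-2-methyloxiran-2-yl]-8-(phenylsulfonyl)-3-(propan-2-yl)octa-1,5-dien-4-yl]oxy}silane
Product: 20 (1R,2E,4S,5R,6Z)-5-[(tert-butyldimethylsilyl)oxy]-1,7-dimethyl-9-(phenylsulfonyl)-4-(propan-2-yl)cyclodeca-2,6-dien-1-ol (both C9 epimers), via lithiated sulfone 19 (not isolated)
Conditions: LiN(iPr)2 (1.3 equiv), THF (0.003 M), −78 → 0 °C; H2O
Reagents that add atoms: none
Why: LiN(iPr)2 removes a proton from C2 next to the phenyl sulfone, the only acidic site of 18, to give the lithiated sulfone 19. The carbanion attacks the epoxide methylene C1 from the rear in an SN2 opening, which forms the C1–C2 bond and releases the C10 lithium alkoxide. The closest known reaction type is the intramolecular alkylation of sulfone-stabilised carbanions by epoxides, which has been used to close medium and large carbocycles. The ten-membered ring closes by attack at the distal oxirane carbon: judged by the breaking C1–O bond, which lies outside the new carbocycle, it is a 10-exo-tet closure, whereas the usage common for epoxide openings calls it the endo (fused transition state) mode because both oxirane carbons become ring members. No stereocenter of the target is created: the C10–O bond is not broken, so C10 keeps the configuration of the epoxide, and the new sulfone-bearing C2 forms as both epimers, which step 14 erases. The step needs attack at C1 and not SN2′ attack at C8 (a seven-membered ring) or attack at C10; C1 is an unhindered primary carbon, C10 is quaternary, C8 is shielded by the branched C7, and a lithium counter-ion without copper or palladium favours direct over allylic substitution. The Z C4=C5 and E C8=C9 alkenes remove rotors and transannular contacts from the chain, and high dilution suppresses intermolecular alkylation. The silyl ether and both alkenes are inert to the base.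

Step 14
Reactants: 20 (1R,2E,4S,5R,6Z)-5-[(tert-butyldimethylsilyl)oxy]-1,7-dimethyl-9-(phenylsulfonyl)-4-(propan-2-yl)cyclodeca-2,6-dien-1-ol (both C9 epimers)
Product: 21 (1R,2E,4S,5R,6Z)-5-[(tert-butyldimethylsilyl)oxy]-1,7-dimethyl-4-(propan-2-yl)cyclodeca-2,6-dien-1-ol
Conditions: 6% Na(Hg), Na2HPO4, MeOH–THF, −20 °C
Reagents that add atoms: none
Why: Reductive desulfonylation by electron transfer: the C–S bond is cleaved and the C2 carbanion is protonated by methanol, so both C2 epimers converge on one compound. The hydroxyl is γ to the sulfone, so no Julia-type elimination is possible, and the phosphate buffer keeps the medium from becoming strongly basic.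

Step 15
Reactants: 21 (1R,2E,4S,5R,6Z)-5-[(tert-butyldimethylsilyl)oxy]-1,7-dimethyl-4-(propan-2-yl)cyclodeca-2,6-dien-1-ol
Product: 22 (1R,2E,4S,5R,6Z)-1,7-dimethyl-4-(propan-2-yl)cyclodeca-2,6-diene-1,5-diol
Conditions: Bu4NF, THF, rt
Reagents that add atoms: none
Why: Fluoride cleavage of the silyl ether, driven by the strength of the Si–F bond; no stereocenter or alkene is affected.

Step 16
Reactants: 22 (1R,2E,4S,5R,6Z)-1,7-dimethyl-4-(propan-2-yl)cyclodeca-2,6-diene-1,5-diol
Product: 23 (1R,2R,3S,4E,6R,10S)-6,10-dimethyl-3-(propan-2-yl)-11-oxabicyclo[8.1.0]undec-4-ene-2,6-diol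
Conditions: Ti(OiPr)4 (1.2 equiv), D-(−)-diisopropyl tartrate (1.4 equiv), tBuOOH (2 equiv), 4 Å MS, CH2Cl2, −20 °C
Reagents that add atoms: tert-butyl hydroperoxide, CC(C)(C)OO
Why: Hydroxyl-directed epoxidation of a secondary allylic alcohol with Ti(OiPr)4 and a tartrate ester: the C6 alkoxide binds titanium and the peroxide oxygen is delivered to C4=C5 only, because the tertiary allylic C10–OH is a very poor substrate and C8=C9 is less electron-rich. Syn addition to the Z alkene gives the cis-fused oxirane. D-(−)-tartrate directs oxygen to the face that makes C5 R, and the 6R alcohol is the fast-reacting (matched) enantiomer for this tartrate, which leads to the erythro epoxy alcohol 4S,5R; this is also the diastereomer favoured by the small O–C–C=C dihedral angle of metal-alkoxide epoxidations of Z-cycloalkenols.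

Step 17
Reactants: 24 4-hydroxybenzoic acid
Product: 26 4-[(tert-butyldimethylsilyl)oxy]benzoic acid, via bis-silylated hydroxybenzoate 25 (not isolated)
Conditions: TBSCl (2.5 equiv), imidazole, DMF, rt; then AcOH–THF–H2O, rt
Reagents that add atoms: tert-butyldimethylsilyl chloride, CC(C)(C)[Si](C)(C)Cl
Why: Both acidic groups are silylated, and the silyl ester, which is far more labile than the aryl silyl ether, is then hydrolysed selectively by aqueous acetic acid.

Step 18
Reactants: 23 (1R,2R,3S,4E,6R,10S)-6,10-dimethyl-3-(propan-2-yl)-11-oxabicyclo[8.1.0]undec-4-ene-2,6-diol; 26 4-[(tert-butyldimethylsilyl)oxy]benzoic acid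
Product: 27 (1R,2R,3S,4E,6R,10S)-6-hydroxy-6,10-dimethyl-3-(propan-2-yl)-11-oxabicyclo[8.1.0]undec-4-en-2-yl 4-[(tert-butyldimethylsilyl)oxy]benzoate
Conditions: DCC, DMAP, CH2Cl2, 0 °C → rt
Reagents that add atoms: none
Why: Steglich esterification: the carbodiimide activates the acid and DMAP transfers the acyl group to the secondary C6 hydroxyl. The tertiary C10 hydroxyl is too hindered to react, and the neutral conditions spare the epoxide.

Step 19
Reactants: 27 (1R,2R,3S,4E,6R,10S)-6-hydroxy-6,10-dimethyl-3-(propan-2-yl)-11-oxabicyclo[8.1.0]undec-4-en-2-yl 4-[(tert-butyldimethylsilyl)oxy]benzoate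
Product: 28 (1R,2R,3S,4E,6R,10S)-6-hydroxy-6,10-dimethyl-3-(propan-2-yl)-11-oxabicyclo[8.1.0]undec-4-en-2-yl 4-hydroxybenzoate
Conditions: Bu4NF, AcOH, THF, 0 °C
Reagents that add atoms: none
Why: Aryl silyl ethers are cleaved rapidly by fluoride. Acetic acid buffers the phenoxide and any alkoxide, so that the ester should neither migrate nor hydrolyse and the epoxide is not opened.

## Compound list

1 | 4-methyl-5,6-dihydro-2H-pyran-2-one | CC1=CC(=O)OCC1 | starting material
2 | (Z)-5-hydroxy-N-methoxy-N,3-dimethylpent-2-enamide | CON(C)C(=O)/C=C(/C)CCO | intermediate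
3 | (Z)-N-methoxy-N,3-dimethyl-5-(phenylsulfanyl)pent-2-enamide | CON(C)C(=O)/C=C(/C)CCSc1ccccc1 | intermediate
4 | (Z)-N-methoxy-N,3-dimethyl-5-(phenylsulfonyl)pent-2-enamide | CON(C)C(=O)/C=C(/C)CCS(=O)(=O)c1ccccc1 | intermediate
5 | (Z)-3-methyl-5-(phenylsulfonyl)pent-2-enal | O=C/C=C(/C)CCS(=O)(=O)c1ccccc1 | intermediate
6 | (R)-4-benzyl-1,3-oxazolidin-2-one | O=C1N[C@H](Cc2ccccc2)CO1 | starting material
7 | 3-methylbutanoyl chloride | CC(C)CC(Cl)=O | starting material
8 | (R)-4-benzyl-3-(3-methylbutanoyl)-1,3-oxazolidin-2-one | CC(C)CC(=O)N1[C@H](Cc2ccccc2)COC1=O | intermediate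
9 | dibutylboron Z-enolate of 8 (not isolated) | CC(C)/C=C(\OB(CCCC)CCCC)N1[C@H](Cc2ccccc2)COC1=O | intermediate
10 | (R)-4-benzyl-3-[(2R,3S,4Z)-3-hydroxy-5-methyl-7-(phenylsulfonyl)-2-(propan-2-yl)hept-4-enoyl]-1,3-oxazolidin-2-one | CC(C)[C@H]([C@@H](O)/C=C(/C)CCS(=O)(=O)c1ccccc1)C(=O)N1[C@H](Cc2ccccc2)COC1=O | intermediate
11 | (R)-4-benzyl-3-[(2R,3S,4Z)-3-[(tert-butyldimethylsilyl)oxy]-5-methyl-7-(phenylsulfonyl)-2-(propan-2-yl)hept-4-enoyl]-1,3-oxazolidin-2-one | CC(C)[C@H]([C@@H](O[Si](C)(C)C(C)(C)C)/C=C(/C)CCS(=O)(=O)c1ccccc1)C(=O)N1[C@H](Cc2ccccc2)COC1=O | intermediate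
12 | (2S,3S,4Z)-3-[(tert-butyldimethylsilyl)oxy]-5-methyl-7-(phenylsulfonyl)-2-(propan-2-yl)hept-4-en-1-ol | CC(C)[C@H]([C@@H](O[Si](C)(C)C(C)(C)C)/C=C(/C)CCS(=O)(=O)c1ccccc1)CO | intermediate
13 | 5-{[(2R,3S,4Z)-3-[(tert-butyldimethylsilyl)oxy]-5-methyl-7-(phenylsulfonyl)-2-(propan-2-yl)hept-4-en-1-yl]sulfanyl}-1-phenyl-1H-tetrazole | CC(C)[C@H]([C@@H](O[Si](C)(C)C(C)(C)C)/C=C(/C)CCS(=O)(=O)c1ccccc1)CSc1nnnn1-c1ccccc1 | intermediate
14 | 5-{[(2R,3S,4Z)-3-[(tert-butyldimethylsilyl)oxy]-5-methyl-7-(phenylsulfonyl)-2-(propan-2-yl)hept-4-en-1-yl]sulfonyl}-1-phenyl-1H-tetrazole | CC(C)[C@H]([C@@H](O[Si](C)(C)C(C)(C)C)/C=C(/C)CCS(=O)(=O)c1ccccc1)CS(=O)(=O)c1nnnn1-c1ccccc1 | intermediate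
15 | (S)-(2-methyloxiran-2-yl)methanol | OC[C@@]1(C)CO1 | starting material
16 | (R)-2-methyloxirane-2-carbaldehyde | O=C[C@@]1(C)CO1 | intermediate
17 | potassium sulfonyl carbanion of 14 (metalated at the CH2 next to the tetrazolyl sulfone; not isolated) | CC(C)[C@H]([C@@H](O[Si](C)(C)C(C)(C)C)/C=C(/C)CCS(=O)(=O)c1ccccc1)C([K])S(=O)(=O)c1nnnn1-c1ccccc1 | intermediate
18 | tert-butyl(dimethyl){[(1E,3S,4R,5Z)-6-methyl-1-[(2S)-2-methyloxiran-2-yl]-8-(phenylsulfonyl)-3-(propan-2-yl)octa-1,5-dien-4-yl]oxy}silane | CC(C)[C@H]([C@@H](O[Si](C)(C)C(C)(C)C)/C=C(/C)CCS(=O)(=O)c1ccccc1)/C=C/[C@@]1(C)CO1 | intermediate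
19 | lithiated sulfone of 18 (lithium on the carbon next to the phenyl sulfone; not isolated) | CC(C)[C@H]([C@@H](O[Si](C)(C)C(C)(C)C)/C=C(/C)CC([Li])S(=O)(=O)c1ccccc1)/C=C/[C@@]1(C)CO1 | intermediate
20 | (1R,2E,4S,5R,6Z)-5-[(tert-butyldimethylsilyl)oxy]-1,7-dimethyl-9-(phenylsulfonyl)-4-(propan-2-yl)cyclodeca-2,6-dien-1-ol (both C9 epimers) | CC(C)[C@H]1/C=C/[C@](C)(O)CC(S(=O)(=O)c2ccccc2)C/C(C)=C\[C@@H]1O[Si](C)(C)C(C)(C)C | intermediate
21 | (1R,2E,4S,5R,6Z)-5-[(tert-butyldimethylsilyl)oxy]-1,7-dimethyl-4-(propan-2-yl)cyclodeca-2,6-dien-1-ol | CC(C)[C@H]1/C=C/[C@](C)(O)CCC/C(C)=C\[C@@H]1O[Si](C)(C)C(C)(C)C | intermediate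
22 | (1R,2E,4S,5R,6Z)-1,7-dimethyl-4-(propan-2-yl)cyclodeca-2,6-diene-1,5-diol | CC(C)[C@H]1/C=C/[C@](C)(O)CCC/C(C)=C\[C@@H]1O | intermediate
23 | (1R,2R,3S,4E,6R,10S)-6,10-dimethyl-3-(propan-2-yl)-11-oxabicyclo[8.1.0]undec-4-ene-2,6-diol | CC(C)[C@H]1/C=C/[C@](C)(O)CCC[C@]2(C)O[C@@H]2[C@@H]1O | intermediate
24 | 4-hydroxybenzoic acid | OC(=O)c1ccc(O)cc1 | starting material
25 | tert-butyldimethylsilyl 4-[(tert-butyldimethylsilyl)oxy]benzoate (not isolated) | CC(C)(C)[Si](C)(C)OC(=O)c1ccc(O[Si](C)(C)C(C)(C)C)cc1 | intermediate
26 | 4-[(tert-butyldimethylsilyl)oxy]benzoic acid | CC(C)(C)[Si](C)(C)Oc1ccc(cc1)C(O)=O | intermediate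
27 | (1R,2R,3S,4E,6R,10S)-6-hydroxy-6,10-dimethyl-3-(propan-2-yl)-11-oxabicyclo[8.1.0]undec-4-en-2-yl 4-[(tert-butyldimethylsilyl)oxy]benzoate | CC(C)[C@H]1/C=C/[C@](C)(O)CCC[C@]2(C)O[C@@H]2[C@@H]1OC(=O)c1ccc(O[Si](C)(C)C(C)(C)C)cc1 | intermediate
28 | (1R,2R,3S,4E,6R,10S)-6-hydroxy-6,10-dimethyl-3-(propan-2-yl)-11-oxabicyclo[8.1.0]undec-4-en-2-yl 4-hydroxybenzoate | CC(C)[C@H]1/C=C/[C@](C)(O)CCC[C@]2(C)O[C@@H]2[C@@H]1OC(=O)c1ccc(O)cc1 | target

## Step count and least certain steps

Total step count: 19 steps. Longest linear sequence: 16 steps (steps 1–4, 6–10, 12–16, 18 and 19).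

**Step 13 (key step).** The most likely failure is misdirected or intermolecular alkylation. Closing a ten-membered ring by SN2 substitution is slow, so attack of the carbanion at C8 in SN2′ fashion (which would close a seven-membered ring) or attack on the epoxide of a second molecule (oligomers) can overtake it. On long exposure to amide base the epoxide may also isomerise to an allylic alkoxide.

Fallback: the order of the two C–C bond formations is exchanged, so that C1–C2 is made intermolecularly on a non-allylic epoxide, where SN2′ is impossible and the electrophile can be used in excess, and the ring is closed by olefination at C8=C9. It sets out from 12 and 15. Alcohol 15 is converted with NaH and 4-methoxybenzyl chloride into the ether F1. The dianion of 12 (nBuLi, 2.1 equiv, THF, −78 °C) opens F1 at its CH2 in the presence of BF3·OEt2 to give the diol F2. The primary alcohol of F2 is converted under the conditions of steps 9 and 10 into the tetrazolyl sulfide F3 and the sulfone F4. DDQ removes the 4-methoxybenzyl group to give the 1,2-diol F5, and SO3·pyridine/DMSO/iPr2NEt oxidises its primary alcohol to the α-hydroxy aldehyde F6. KN(SiMe3)2 (2.2 equiv) in DME under high dilution should then effect an intramolecular Julia–Kocienski olefination that comes back to the route at 20. The ring is closed there by carbonyl addition, which tolerates medium-ring strain better than substitution; the E/Z ratio of that closure would be the point to watch.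

**Step 16.** The most likely failure is poor facial selectivity or a stalled reaction. If the ring holds the C6–O bond far from the plane of C4=C5, delivery to the face that gives the threo (trans) epoxy alcohol becomes competitive. The hindered Z-allylic secondary alcohol may also turn over slowly on titanium, and the Lewis-acidic alkoxide species derived from Ti(OiPr)4 could promote transannular opening of the new epoxide by the C10 hydroxyl.

Fallback: the opposite, peracid-type selectivity is used together with a double inversion at C6. It sets out from 22. A Mitsunobu reaction with 4-nitrobenzoic acid (PPh3, DIAD) gives the inverted ester F7, and K2CO3 in MeOH gives the C6-epimeric diol F8. mCPBA, which reacts with medium-ring Z-allylic alcohols through a large O–C–C=C dihedral angle and gives the trans (threo) epoxy alcohol, should then deliver the 4S,5R epoxide F9. A second Mitsunobu reaction, this time with acid 26, inverts C6 back and installs the ester in the same operation, so the route is rejoined at 27.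

**Step 12.** The most likely failure is erosion of E selectivity together with loss of the electrophile. Aldehyde 16 is small, volatile and strongly electrophilic, an α-oxygenated aldehyde can give more of the syn adduct (Z alkene) than a simple one, and the alkoxide formed on addition sits next to an epoxide and could rearrange before the Smiles step.

Fallback: C9, C10 and C1 are brought in as a bulkier, non-volatile chlorohydrin aldehyde, and the epoxide is closed after the olefination. It sets out from 15 and 14. LiCl and AcOH in THF open 15 at its CH2 to the chloro diol F10, TESOTf and 2,6-lutidine give the bis-silyl ether F11, and Swern conditions ((COCl)2, DMSO, Et3N) convert the primary silyl ether directly into the aldehyde F12. Olefination of 14 with F12 under the conditions of step 12 gives the E alkene F13. HF·pyridine removes the triethylsilyl group selectively to give the chlorohydrin F14, and K2CO3 in MeOH then closes the epoxide, which returns to the route at 18.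

**Step 1.** The most likely failure is incomplete or reversed ring opening. The Z-hydroxy amide 2 is predisposed to close back to lactone 1 on work-up, concentration or chromatography, and the aluminium amide could add to the unsaturated lactone in conjugate fashion.

Fallback: the lactone is opened at its alkyl C–O bond by sulfur instead of at the acyl carbon by nitrogen, so that no free hydroxyl is ever present to close the ring again. It sets out from 1. PhSNa (from PhSH and NaH) in DMF at 80 °C attacks the O–CH2 carbon of 1 in an SN2 reaction and releases the conjugated carboxylate; conjugate addition at the β,β-disubstituted position is reversible, whereas this alkyl–oxygen cleavage is not. Acidification gives the Z-enoic acid F15 with the ring geometry intact. EDC·HCl, HOBt, MeNH(OMe)·HCl and iPr2NEt in CH2Cl2 then convert F15 into the Weinreb amide 3, where the route is rejoined and step 2 is no longer needed.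

## Further compounds

F1 | step 13 | (R)-2-{[(4-methoxybenzyl)oxy]methyl}-2-methyloxirane | COc1ccc(COC[C@@]2(C)CO2)cc1
F2 | step 13 | (2S,3S,4Z,9R)-3-[(tert-butyldimethylsilyl)oxy]-10-[(4-methoxybenzyl)oxy]-5,9-dimethyl-7-(phenylsulfonyl)-2-(propan-2-yl)dec-4-ene-1,9-diol (both C7 epimers) | CC(C)[C@H]([C@@H](O[Si](C)(C)C(C)(C)C)/C=C(/C)CC(S(=O)(=O)c1ccccc1)C[C@@](C)(O)COCc1ccc(OC)cc1)CO
F3 | step 13 | tetrazolyl sulfide from F2 (primary OH replaced by 1-phenyl-1H-tetrazol-5-ylsulfanyl) | CC(C)[C@H]([C@@H](O[Si](C)(C)C(C)(C)C)/C=C(/C)CC(S(=O)(=O)c1ccccc1)C[C@@](C)(O)COCc1ccc(OC)cc1)CSc1nnnn1-c1ccccc1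
F4 | step 13 | tetrazolyl sulfone from F3 | CC(C)[C@H]([C@@H](O[Si](C)(C)C(C)(C)C)/C=C(/C)CC(S(=O)(=O)c1ccccc1)C[C@@](C)(O)COCc1ccc(OC)cc1)CS(=O)(=O)c1nnnn1-c1ccccc1
F5 | step 13 | 1,2-diol from F4 (4-methoxybenzyl ether cleaved) | CC(C)[C@H]([C@@H](O[Si](C)(C)C(C)(C)C)/C=C(/C)CC(S(=O)(=O)c1ccccc1)C[C@@](C)(O)CO)CS(=O)(=O)c1nnnn1-c1ccccc1
F6 | step 13 | α-hydroxy aldehyde from F5 (primary alcohol oxidised) | CC(C)[C@H]([C@@H](O[Si](C)(C)C(C)(C)C)/C=C(/C)CC(S(=O)(=O)c1ccccc1)C[C@@](C)(O)C=O)CS(=O)(=O)c1nnnn1-c1ccccc1
F7 | step 16 | (1S,2Z,7R,8E,10S)-7-hydroxy-3,7-dimethyl-10-(propan-2-yl)cyclodeca-2,8-dien-1-yl 4-nitrobenzoate (ester of the C6 epimer of 22) | CC(C)[C@H]1/C=C/[C@](C)(O)CCC/C(C)=C\[C@H]1OC(=O)c1ccc(cc1)[N+]([O-])=O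
F8 | step 16 | (1R,2E,4S,5S,6Z)-1,7-dimethyl-4-(propan-2-yl)cyclodeca-2,6-diene-1,5-diol (C6 epimer of 22) | CC(C)[C@H]1/C=C/[C@](C)(O)CCC/C(C)=C\[C@H]1O
F9 | step 16 | (1R,2S,3S,4E,6R,10S)-6,10-dimethyl-3-(propan-2-yl)-11-oxabicyclo[8.1.0]undec-4-ene-2,6-diol (C6 epimer of 23) | CC(C)[C@H]1/C=C/[C@](C)(O)CCC[C@]2(C)O[C@@H]2[C@H]1O
F10 | step 12 | (S)-3-chloro-2-methylpropane-1,2-diol | OC[C@@](O)(C)CCl
F11 | step 12 | (S)-3-chloro-2-methyl-1,2-bis[(triethylsilyl)oxy]propane | CC[Si](CC)(CC)OC[C@@](O[Si](CC)(CC)CC)(C)CCl
F12 | step 12 | (S)-3-chloro-2-methyl-2-[(triethylsilyl)oxy]propanal | O=C[C@@](O[Si](CC)(CC)CC)(C)CCl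
F13 | step 12 | E-alkene from 14 and F12: open-chain C10 triethylsilyl ether with C1 chloride, C6 silyl ether and C2 phenyl sulfone | CC(C)[C@H]([C@@H](O[Si](C)(C)C(C)(C)C)/C=C(/C)CCS(=O)(=O)c1ccccc1)/C=C/[C@@](O[Si](CC)(CC)CC)(C)CCl
F14 | step 12 | chlorohydrin from F13 (C10 hydroxyl free) | CC(C)[C@H]([C@@H](O[Si](C)(C)C(C)(C)C)/C=C(/C)CCS(=O)(=O)c1ccccc1)/C=C/[C@@](O)(C)CCl
F15 | step 1 | (Z)-3-methyl-5-(phenylsulfanyl)pent-2-enoic acid | OC(=O)/C=C(/C)CCSc1ccccc1
A1 | alternative 1 | (1R,2Z,7R,8E,10S)-3,7-dimethyl-10-(propan-2-yl)-7-[(triethylsilyl)oxy]cyclodeca-2,8-dien-1-ol | CC(C)[C@H]1/C=C/[C@](C)(O[Si](CC)(CC)CC)CCC/C(C)=C\[C@@H]1O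
A2 | alternative 1 | (2S,3E,5R,9Z)-10-iodo-5,9-dimethyl-2-(propan-2-yl)-5-[(triethylsilyl)oxy]deca-3,9-dienal | CC(C)[C@H](C=O)/C=C/[C@](C)(O[Si](CC)(CC)CC)CCC/C(C)=C\I
A3 | alternative 2 | (1E,3R,4S,5E,7R)-7-hydroxy-3-[(4-methoxybenzyl)oxy]-7-methyl-4-(propan-2-yl)cyclodeca-1,5-dien-1-yl trifluoromethanesulfonate | CC(C)[C@H]1/C=C/[C@](C)(O)CCC/C(OS(=O)(=O)C(F)(F)F)=C\[C@@H]1OCc2ccc(OC)cc2
A4 | alternative 2 | (1R,2S,3R)-1-{(E)-2-[(4-methoxybenzyl)oxy]ethenyl}-3-methyl-2-[(E)-3-methylbut-1-en-1-yl]cyclohexane-1,3-diol | CC(C)/C=C/[C@H]1[C@](C)(O)CCC[C@@]1(O)/C=C/OCc1ccc(OC)cc1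
A5 | alternative 3 | tert-butyl{[(1R,2Z,7R,8E,10S)-3,7-dimethyl-10-(propan-2-yl)-7-[(triethylsilyl)oxy]cyclodeca-2,8-dien-1-yl]oxy}dimethylsilane | CC(C)[C@H]1/C=C/[C@](C)(O[Si](CC)(CC)CC)CCC/C(C)=C\[C@@H]1O[Si](C)(C)C(C)(C)C
A6 | alternative 3 | tert-butyl{[(4R,5E,7S,8R,9Z)-10-iodo-4-methyl-7-(propan-2-yl)-4-[(triethylsilyl)oxy]undeca-1,5,9-trien-8-yl]oxy}dimethylsilane | CC(C)[C@H]([C@@H](O[Si](C)(C)C(C)(C)C)/C=C(/C)I)/C=C/[C@](C)(O[Si](CC)(CC)CC)CC=C
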